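**Retrosynthetic overview**
- The target is reached by hydrogenolysis of two benzyl ethers and chelation-controlled 5-O-demethylation of 6-benzyloxy-2-(3-benzyloxy-4-methoxyphenyl)-5,7,8-trimethoxyflavone; 6-OBn and 5-OMe distinguish the two A-ring hydroxyls from the 7,8-OMe groups.
- The pyranone ring (ring C, the only ring formed) comes from I2/DMSO oxidative cyclisation of a 2'-hydroxychalcone.
- The chalcone comes from a Claisen–Schmidt aldol condensation (key C–C bond, Cα–Cβ) of 5-benzyloxy-2-hydroxy-3,4,6-trimethoxyacetophenone with O-benzylisovanillin.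
- The acetophenone comes from 3,4,5-trimethoxyphenol by O-methylation, Friedel–Crafts acetylation with ortho-demethylation, Elbs para-hydroxylation and selective benzylation.
- Rings A and B are bought as arenes; ring C is closed last.

Assumption: the target has no stereocentre, so no enantiocontrol is needed; the only stereo-element in the route is the E alkene of the chalcone, and two transient intermediates are racemic. Compound numbers follow the forward route.

**Step 1**
Reactants: 1 3,4,5-trimethoxyphenol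
Product: 2 1,2,3,5-tetramethoxybenzene
Conditions: MeI (1.5 equiv), K2CO3, acetone, reflux
Reagents that add atoms: iodomethane, CI
Why: Williamson O-methylation of the single phenol gives the symmetrical tetramethyl ether with two equivalent free ring positions.

**Step 2**
Reactants: 2 1,2,3,5-tetramethoxybenzene
Product: 4 1-(2-hydroxy-3,4,6-trimethoxyphenyl)ethanone, via 2,3,4,6-tetramethoxyacetophenone 3 (not isolated)
Conditions: AcCl (1.2 equiv), AlCl3 (2.5 equiv), Et2O, 0 °C to rt; then ice/HCl
Reagents that add atoms: acetyl chloride, CC(Cl)=O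
Why: Friedel–Crafts acylation can only occur at the two equivalent CH positions, and the AlCl3-chelated ketone then cleaves the ortho-methoxy group that is buttressed by a neighbouring OMe (chelation-assisted ortho-demethylation).

**Step 3**
Reactants: 4 1-(2-hydroxy-3,4,6-trimethoxyphenyl)ethanone
Product: 6 1-(2,5-dihydroxy-3,4,6-trimethoxyphenyl)ethanone, via aryl sulfate 5 (not isolated)
Conditions: K2S2O8 (1.1 equiv), 10% aq KOH, 15–20 °C, 24 h; acidify to pH 4 and extract unreacted 4; then conc. HCl, Na2SO3, 85 °C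
Reagents that add atoms: potassium peroxodisulfate, [K+].[K+].[O-]S(=O)(=O)OOS(=O)(=O)[O-]
Why: Elbs persulfate oxidation attacks the phenoxide para to O−, which is the only free ring position, and the aryl sulfate is hydrolysed by acid to the hydroquinone.

**Step 4**
Reactants: 6 1-(2,5-dihydroxy-3,4,6-trimethoxyphenyl)ethanone
Product: 7 1-(5-benzyloxy-2-hydroxy-3,4,6-trimethoxyphenyl)ethanone
Conditions: BnBr (1.05 equiv), K2CO3 (1.1 equiv), DMF, rt
Reagents that add atoms: benzyl bromide, BrCc1ccccc1
Why: Selective Williamson benzylation occurs at the 5-OH because the 2-OH is deactivated by its hydrogen bond to the acetyl carbonyl.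

**Step 5**
Reactants: 7 1-(5-benzyloxy-2-hydroxy-3,4,6-trimethoxyphenyl)ethanone; 8 3-benzyloxy-4-methoxybenzaldehyde
Product: 10 (E)-1-(5-benzyloxy-2-hydroxy-3,4,6-trimethoxyphenyl)-3-(3-benzyloxy-4-methoxyphenyl)prop-2-en-1-one, via β-hydroxy ketone 9 (not isolated)
Conditions: 50% aq KOH (10 equiv), EtOH, rt, 48 h, Ar; then dil. HCl, 0 °C
Reagents that add atoms: none
Why: Claisen–Schmidt (crossed aldol) condensation of the methyl ketone enolate with a non-enolisable aldehyde, followed by E1cB dehydration, gives the thermodynamically favoured E-enone; any flavanone formed by ring closure is carried into step 6.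

**Step 6**
Reactants: 10 (E)-1-(5-benzyloxy-2-hydroxy-3,4,6-trimethoxyphenyl)-3-(3-benzyloxy-4-methoxyphenyl)prop-2-en-1-one
Product: 12 6-benzyloxy-2-(3-benzyloxy-4-methoxyphenyl)-5,7,8-trimethoxy-4H-chromen-4-one, via flavanone 11 (not isolated)
Conditions: I2 (10 mol%), DMSO, 120 °C, 3–6 h; aq Na2S2O3 quench
Reagents that add atoms: none
Why: In this iodine/DMSO oxidative cyclisation the free 2'-OH closes by intramolecular oxa-Michael addition and the resulting racemic flavanone is dehydrogenated by iodine, which DMSO regenerates; 6'-OMe is blocked, so only one regioisomer can form.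

**Step 7**
Reactants: 12 6-benzyloxy-2-(3-benzyloxy-4-methoxyphenyl)-5,7,8-trimethoxy-4H-chromen-4-one
Product: 13 6-hydroxy-2-(3-hydroxy-4-methoxyphenyl)-5,7,8-trimethoxy-4H-chromen-4-one
Conditions: H2 (1 atm), 10% Pd/C, THF–MeOH, rt
Reagents that add atoms: none
Why: Catalytic hydrogenolysis cleaves both aryl benzyl ethers while the vinylogous-ester C2=C3 bond of the flavone and the methyl ethers are inert at 1 atm and rt.

**Step 8**
Reactants: 13 6-hydroxy-2-(3-hydroxy-4-methoxyphenyl)-5,7,8-trimethoxy-4H-chromen-4-one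
Product: 14 5,6-dihydroxy-2-(3-hydroxy-4-methoxyphenyl)-7,8-dimethoxy-4H-chromen-4-one (5,6,3'-trihydroxy-7,8,4'-trimethoxyflavone)
Conditions: anhydrous AlCl3 (6 equiv), MeCN, 60 °C, 1–2 h; then 2 M HCl, 60 °C
Reagents that add atoms: none
Why: Chelation-controlled Lewis-acid ether cleavage: aluminium bound between C4=O and the peri 5-OMe (helped by the adjacent 6-O–Al phenoxide) activates only that methyl, so the 7-, 8- and 4'-OMe groups survive.

**Compound list**
1 | 3,4,5-trimethoxyphenol | COc1cc(O)cc(OC)c1OC | starting material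
2 | 1,2,3,5-tetramethoxybenzene | COc1cc(OC)c(OC)c(OC)c1 | intermediate
3 | 1-(2,3,4,6-tetramethoxyphenyl)ethanone (2,3,4,6-tetramethoxyacetophenone) | CC(=O)c1c(OC)c(OC)c(OC)cc1OC | intermediate
4 | 1-(2-hydroxy-3,4,6-trimethoxyphenyl)ethanone | CC(=O)c1c(O)c(OC)c(OC)cc1OC | intermediate
5 | 3-acetyl-4-hydroxy-2,5,6-trimethoxyphenyl hydrogen sulfate (aryl sulfate, potassium salt in the flask) | CC(=O)c1c(O)c(OC)c(OC)c(OS(=O)(=O)O)c1OC | intermediate
6 | 1-(2,5-dihydroxy-3,4,6-trimethoxyphenyl)ethanone | CC(=O)c1c(O)c(OC)c(OC)c(O)c1OC | intermediate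
7 | 1-(5-benzyloxy-2-hydroxy-3,4,6-trimethoxyphenyl)ethanone | CC(=O)c1c(O)c(OC)c(OC)c(OCc2ccccc2)c1OC | intermediate
8 | 3-benzyloxy-4-methoxybenzaldehyde (O-benzylisovanillin) | COc1ccc(C=O)cc1OCc1ccccc1 | starting material
9 | racemic 1-(5-benzyloxy-2-hydroxy-3,4,6-trimethoxyphenyl)-3-(3-benzyloxy-4-methoxyphenyl)-3-hydroxypropan-1-one (β-hydroxy ketone) | COc1ccc(C(O)CC(=O)c2c(O)c(OC)c(OC)c(OCc3ccccc3)c2OC)cc1OCc1ccccc1 | intermediate
10 | (E)-1-(5-benzyloxy-2-hydroxy-3,4,6-trimethoxyphenyl)-3-(3-benzyloxy-4-methoxyphenyl)prop-2-en-1-one | COc1ccc(/C=C/C(=O)c2c(O)c(OC)c(OC)c(OCc3ccccc3)c2OC)cc1OCc1ccccc1 | intermediate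
11 | racemic 6-benzyloxy-2-(3-benzyloxy-4-methoxyphenyl)-5,7,8-trimethoxychroman-4-one (flavanone) | COc1ccc(C2CC(=O)c3c(OC)c(OCc4ccccc4)c(OC)c(OC)c3O2)cc1OCc1ccccc1 | intermediate
12 | 6-benzyloxy-2-(3-benzyloxy-4-methoxyphenyl)-5,7,8-trimethoxy-4H-chromen-4-one | COc1ccc(-c2cc(=O)c3c(OC)c(OCc4ccccc4)c(OC)c(OC)c3o2)cc1OCc1ccccc1 | intermediate
13 | 6-hydroxy-2-(3-hydroxy-4-methoxyphenyl)-5,7,8-trimethoxy-4H-chromen-4-one | COc1ccc(-c2cc(=O)c3c(OC)c(O)c(OC)c(OC)c3o2)cc1O | intermediate
14 | 5,6-dihydroxy-2-(3-hydroxy-4-methoxyphenyl)-7,8-dimethoxy-4H-chromen-4-one (achiral) | COc1ccc(-c2cc(=O)c3c(O)c(O)c(OC)c(OC)c3o2)cc1O | target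

**Totals**
Total step count: 8. Longest linear sequence: 8 steps (1 to 14).

**Steps most likely to fail, with fallbacks**

Step 3 (Elbs oxidation; typically modest conversion, and the electron-rich hydroquinone is air-sensitive). The fallback sets out from 4 and replaces direct hydroxylation by a formylation/oxidation sequence. Duff formylation (hexamethylenetetramine, TFA, 80 °C, then aq HCl) at the only free position, para to the phenol, gives 3-acetyl-4-hydroxy-2,5,6-trimethoxybenzaldehyde F1. Dakin oxidation of this p-hydroxybenzaldehyde (H2O2, aq NaOH, 0 °C to rt under N2, Na2S2O4 in the acidic work-up) then gives the hydroquinone, and the route is rejoined at 6.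

Step 5 (aldol on a di-ortho-substituted, hindered ketone; slow reaction, Cannizzaro loss of aldehyde, chalcone/flavanone mixtures). The fallback sets out from 7 and makes the same C–C bond by an intermolecular Claisen-type C-aroylation. Commercial 3-benzyloxy-4-methoxybenzoic acid is converted with oxalyl chloride/cat. DMF into 3-benzyloxy-4-methoxybenzoyl chloride F2. The lithium dianion of 7 (LiHMDS, 3.5 equiv, THF, −78 °C) is acylated with it to give 1-(5-benzyloxy-2-hydroxy-3,4,6-trimethoxyphenyl)-3-(3-benzyloxy-4-methoxyphenyl)propane-1,3-dione F3. Cyclodehydration (p-TsOH, toluene, reflux) gives the flavone directly, so the route is rejoined at 12 without the chalcone or the oxidation step.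

Step 8 (selectivity of the final demethylation in the presence of free phenols; risk of cleaving the 7-OMe next to 6-OH or the 4'-OMe next to 3'-OH). The fallback sets out from 12 and reverses the order of the two deprotections so that no free phenol is present during the Lewis-acid step. MgBr2·OEt2 (MeCN–toluene, 80 °C) cleaves only the carbonyl-chelated 5-OMe and gives 6-benzyloxy-2-(3-benzyloxy-4-methoxyphenyl)-5-hydroxy-7,8-dimethoxy-4H-chromen-4-one F4. Hydrogenolysis (H2, Pd/C, THF–MeOH, rt) of both benzyl ethers then rejoins the route at 14.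

**Further compounds**
F1 | step 3 | 3-acetyl-4-hydroxy-2,5,6-trimethoxybenzaldehyde | CC(=O)c1c(O)c(OC)c(OC)c(C=O)c1OC
F2 | step 5 | 3-benzyloxy-4-methoxybenzoyl chloride | COc1ccc(C(Cl)=O)cc1OCc1ccccc1
F3 | step 5 | 1-(5-benzyloxy-2-hydroxy-3,4,6-trimethoxyphenyl)-3-(3-benzyloxy-4-methoxyphenyl)propane-1,3-dione | COc1ccc(C(=O)CC(=O)c2c(O)c(OC)c(OC)c(OCc3ccccc3)c2OC)cc1OCc1ccccc1
F4 | step 8 | 6-benzyloxy-2-(3-benzyloxy-4-methoxyphenyl)-5-hydroxy-7,8-dimethoxy-4H-chromen-4-one | COc1ccc(-c2cc(=O)c3c(O)c(OCc4ccccc4)c(OC)c(OC)c3o2)cc1OCc1ccccc1
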